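The flavone is cut at the O1–C8a bond of ring C. Ring A carries oxygen at C5 and C8a, methoxy at C6 and C8 and a hydroxyl at C7, so it is mirror-symmetric about the C4a–C7 axis and maps onto acetosyringone once both carbons ortho to the acyl group bear bromine. In the key step the enol oxygen of a 1-(2,6-dibromoaryl)-3-aryl-1,3-diketone displaces one of the two equivalent bromides under copper catalysis. This closes the pyranone and leaves the other bromide at C5 as the handle for the last oxygen. The precursor is the O-benzyl-protected dibromo diketone, assembled by Claisen condensation.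

Key step: step 4

Remark: the 1,3-diketone is drawn as its diketo tautomer although it should exist mainly as the chelated enol; the target and all intermediates are achiral, so no stereocontrol is required.

Step 1
Reactants: 1 acetosyringone, 1-(4-hydroxy-3,5-dimethoxyphenyl)ethanone
Product: 2 1-[4-(benzyloxy)-3,5-dimethoxyphenyl]ethanone
Conditions: BnBr (1.2 equiv), K2CO3 (2 equiv), DMF, 60 °C
Reagents that add atoms: benzyl bromide, BrCc1ccccc1
Why: Williamson ether synthesis: the phenol, acidified by the para acetyl group, is fully ionised by K2CO3 and the phenoxide displaces bromide from the benzylic carbon by SN2 despite the two flanking methoxy groups.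

Step 2
Reactants: 2 1-[4-(benzyloxy)-3,5-dimethoxyphenyl]ethanone
Product: 3 1-[4-(benzyloxy)-2,6-dibromo-3,5-dimethoxyphenyl]ethanone
Conditions: NBS (2.3 equiv), MeCN, rt → 50 °C, dark
Reagents that add atoms: N-bromosuccinimide, O=C1CCC(=O)N1Br
Why: Electrophilic aromatic bromination: the only two ring hydrogens each sit ortho to one methoxy group and para to the other, and NBS in MeCN releases no HBr, so acid-catalysed enolisation and bromination of the acetyl methyl group should stay slow while the unactivated benzyl ring is left alone.

Step 3
Reactants: 3 1-[4-(benzyloxy)-2,6-dibromo-3,5-dimethoxyphenyl]ethanone; 4 methyl 2,3-dimethoxybenzoate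
Product: 5 1-[4-(benzyloxy)-2,6-dibromo-3,5-dimethoxyphenyl]-3-(2,3-dimethoxyphenyl)propane-1,3-dione
Conditions: NaH (3 equiv), THF, 0 °C → reflux; then 1 M HCl
Reagents that add atoms: none
Why: Crossed Claisen condensation: only ketone 3 can enolise, its carbonyl is shielded by two ortho bromines so self-aldol is suppressed, the enolate terminus is unhindered, the fully substituted ring A offers no benzyne or halogen-migration pathway, and deprotonation of the 1,3-diketone product drives the equilibrium.

Step 4
Reactants: 5 1-[4-(benzyloxy)-2,6-dibromo-3,5-dimethoxyphenyl]-3-(2,3-dimethoxyphenyl)propane-1,3-dione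
Product: 6 7-(benzyloxy)-5-bromo-6,8-dimethoxy-2-(2,3-dimethoxyphenyl)chromen-4-one
Conditions: CuI (10 mol %), 1,10-phenanthroline (20 mol %), K2CO3 (2 equiv), DMF (0.05 M), 110 °C, N2
Reagents that add atoms: none
Why: K2CO3 converts 5 into its potassium enolate, and the enolate oxygen on the carbon that bears ring B binds monovalent copper and so places the metal beside a C–Br bond ortho to the acyl group; oxidative addition gives a trivalent copper aryl alkoxide chelate, and C–O reductive elimination forms O1–C8a and returns monovalent copper. The closest known reaction type is the intramolecular Ullmann O-arylation of 1-(2-haloaryl)-1,3-diketones to chromones and flavones. Ring C, the six-membered pyranone, is closed in a formally 6-exo-trig mode, the enol oxygen adding to the sp2 carbon C8a while the departing bromide lies outside the new ring. No stereocentre is created. Three selectivities are needed and the substrate supplies all of them: oxygen rather than carbon arylation, because attack by the central carbon would give a four-membered benzocyclobutenone; either bromide, because the two are related by the mirror plane of ring A; and one bromide only, because after closure no enol oxygen is left and the C4 carbonyl oxygen cannot reach C5. Working dilute and stopping at full conversion should keep the peri-activated C5–Br of 6 from coupling with unreacted enolate.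

Step 5
Reactants: 6 7-(benzyloxy)-5-bromo-6,8-dimethoxy-2-(2,3-dimethoxyphenyl)chromen-4-one
Product: 7 7-(benzyloxy)-5-hydroxy-6,8-dimethoxy-2-(2,3-dimethoxyphenyl)chromen-4-one
Conditions: Cu(acac)2 (5 mol %), N,N'-bis(4-hydroxy-2,6-dimethylphenyl)oxalamide (5 mol %), LiOH·H2O (3 equiv), DMSO–H2O (4:1), 80 °C; then 1 M HCl, rt → 50 °C
Reagents that add atoms: lithium hydroxide monohydrate, [Li+].[OH-].O
Why: Ullmann-type copper-catalysed hydroxylation of an aryl bromide: the peri C4 carbonyl chelates copper next to C5–Br as in 1-haloanthraquinones, and any hydroxide-induced opening of ring C is reversed on acidification and is harmless because the opened form carries equivalent oxygens at C5 and C8a, so either re-closure returns the same flavone.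

Step 6
Reactants: 7 7-(benzyloxy)-5-hydroxy-6,8-dimethoxy-2-(2,3-dimethoxyphenyl)chromen-4-one
Product: 8 5,7-dihydroxy-6,8-dimethoxy-2-(2,3-dimethoxyphenyl)chromen-4-one (5,7-dihydroxy-6,8,2',3'-tetramethoxyflavone)
Conditions: H2 (1 atm), 10 % Pd/C, EtOAc–MeOH, rt
Reagents that add atoms: none
Why: Catalytic hydrogenolysis of an aryl benzyl ether: at 1 atm and room temperature the benzylic C–O bond is cleaved while the conjugated C2=C3 bond of the chromone, the aryl methyl ethers and the chelated 5-hydroxyl should remain untouched.

Compound list
1 | acetosyringone, 1-(4-hydroxy-3,5-dimethoxyphenyl)ethanone | CC(=O)c1cc(OC)c(O)c(OC)c1 | starting material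
2 | 1-[4-(benzyloxy)-3,5-dimethoxyphenyl]ethanone | CC(=O)c1cc(OC)c(OCc2ccccc2)c(OC)c1 | intermediate
3 | 1-[4-(benzyloxy)-2,6-dibromo-3,5-dimethoxyphenyl]ethanone | CC(=O)c1c(Br)c(OC)c(OCc2ccccc2)c(OC)c1Br | intermediate
4 | methyl 2,3-dimethoxybenzoate | COC(=O)c1cccc(OC)c1OC | starting material
5 | 1-[4-(benzyloxy)-2,6-dibromo-3,5-dimethoxyphenyl]-3-(2,3-dimethoxyphenyl)propane-1,3-dione | COc1cccc(C(=O)CC(=O)c2c(Br)c(OC)c(OCc3ccccc3)c(OC)c2Br)c1OC | intermediate
6 | 7-(benzyloxy)-5-bromo-6,8-dimethoxy-2-(2,3-dimethoxyphenyl)chromen-4-one | COc1cccc(-c2cc(=O)c3c(Br)c(OC)c(OCc4ccccc4)c(OC)c3o2)c1OC | intermediate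
7 | 7-(benzyloxy)-5-hydroxy-6,8-dimethoxy-2-(2,3-dimethoxyphenyl)chromen-4-one | COc1cccc(-c2cc(=O)c3c(O)c(OC)c(OCc4ccccc4)c(OC)c3o2)c1OC | intermediate
8 | 5,7-dihydroxy-6,8-dimethoxy-2-(2,3-dimethoxyphenyl)chromen-4-one | COc1cccc(-c2cc(=O)c3c(O)c(OC)c(O)c(OC)c3o2)c1OC | target

Total step count: 6. Longest linear sequence: 6 steps, from 1 to 8; ester 4 enters at step 3.

Steps most likely to fail

Step 5. The hydroxide needed for the C–O coupling may open ring C and then cleave the resulting diketone by retro-Claisen fragmentation, or the crowded C5–Br bond may be reduced instead of substituted. The fallback sets out from 6 and uses methoxide as the oxygen nucleophile. NaOMe, CuBr, DMF–MeOH, 110 °C (copper-catalysed methoxylation, a substitution that bromoflavones are known to tolerate) should give 7-(benzyloxy)-5,6,8-trimethoxy-2-(2,3-dimethoxyphenyl)chromen-4-one F1. BCl3 with pentamethylbenzene in CH2Cl2, −78 → 0 °C, should then cleave the 5-methyl ether, activated by chelation to the C4 carbonyl, together with the benzyl ether. This comes back to the route at 8 and makes step 6 unnecessary.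

Step 2. Bromination of the acetyl methyl group through the enol may compete with the second, slower ring bromination. The fallback sets out from 2 and removes the enolisable carbonyl for the duration of the halogenation. NaBH4 in MeOH should give racemic 1-[4-(benzyloxy)-3,5-dimethoxyphenyl]ethanol F2, whose ring is also more electron-rich. NBS in MeCN should then give racemic 1-[4-(benzyloxy)-2,6-dibromo-3,5-dimethoxyphenyl]ethanol F3. Oxidation with Dess–Martin periodinane in CH2Cl2 comes back to the route at 3.

Step 4. The diketonate may hold copper as an unreactive O,O-chelate, or the surviving peri-activated bromide may be reduced or may couple with a second enolate molecule. The fallback sets out from 3 and installs both ring A oxygens before ring C is built, so that the ring closes by dehydration and not by arylation. CuI, 1,10-phenanthroline, KOH, DMSO–H2O, 110 °C (ortho-acyl-assisted double hydroxylation, which the simple ketone should tolerate) should give 1-[4-(benzyloxy)-2,6-dihydroxy-3,5-dimethoxyphenyl]ethanone F4. Claisen condensation of its trianion with 4 (LiN(SiMe3)2, 4.5 equiv, THF, −78 °C → rt) should give 1-[4-(benzyloxy)-2,6-dihydroxy-3,5-dimethoxyphenyl]-3-(2,3-dimethoxyphenyl)propane-1,3-dione F5. Acid cyclodehydration (TsOH·H2O cat., toluene, 90 °C) onto either of the two equivalent phenols comes back to the route at 7.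

Further compounds
F1 | step 5 | 7-(benzyloxy)-5,6,8-trimethoxy-2-(2,3-dimethoxyphenyl)chromen-4-one | COc1cccc(-c2cc(=O)c3c(OC)c(OC)c(OCc4ccccc4)c(OC)c3o2)c1OC
F2 | step 2 | racemic 1-[4-(benzyloxy)-3,5-dimethoxyphenyl]ethanol | CC(O)c1cc(OC)c(OCc2ccccc2)c(OC)c1
F3 | step 2 | racemic 1-[4-(benzyloxy)-2,6-dibromo-3,5-dimethoxyphenyl]ethanol | CC(O)c1c(Br)c(OC)c(OCc2ccccc2)c(OC)c1Br
F4 | step 4 | 1-[4-(benzyloxy)-2,6-dihydroxy-3,5-dimethoxyphenyl]ethanone | CC(=O)c1c(O)c(OC)c(OCc2ccccc2)c(OC)c1O
F5 | step 4 | 1-[4-(benzyloxy)-2,6-dihydroxy-3,5-dimethoxyphenyl]-3-(2,3-dimethoxyphenyl)propane-1,3-dione | COc1cccc(C(=O)CC(=O)c2c(O)c(OC)c(OCc3ccccc3)c(OC)c2O)c1OC
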